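**Retrosynthetic overview**

1. The strategy rests on the benzene ring of dihydrobenzofuran A. It carries only O1 at C7a, C3 at C3a and the stilbene vinyl group at C5, so it is cut into three alkynes, two of them tethered through C3–C2–O1.
2. Key disconnection: a ruthenium-catalysed (2+2+2) union of silyl ynol ether 1,6-diyne 22 (ring B plus the acyclic anti C2/C3 pair of ring A) with benzofuranyl enyne 33 forms C3a–C7a, C4–C5 and C6–C7. C7 desilylation and ninefold demethylation follow.
3. Diyne 22: the C2–C3 bond of ring A comes from an anti allenylzinc addition of a ring B propargylic mesylate to 4-methoxybenzaldehyde; the ynol ether comes from the carbinol and trichloroethylene.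
4. Ring B is made by an enantioselective dirhodium carbene C–H insertion and C2 epimerisation to trans. Ring C (enyne 33) is made by cyclodehydration of an aryloxy ketone, C2–H arylation, Takai olefination and Sonogashira coupling.
5. Order of ring formation: B (step 5), C (step 15), then the dihydrofuran ring and the benzene ring of A together (step 22).

Key step: step 22

Abbreviations: ArB = (2S,3S)-3-(3,5-dimethoxyphenyl)-6-methoxy-2-(4-methoxyphenyl)-2,3-dihydro-1-benzofuran-4-yl; ArC = 3-(3,5-dimethoxyphenyl)-6-methoxy-2-(4-methoxyphenyl)-1-benzofuran-4-yl.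

Assumption (remark on the chemistry): the antipode named for BINOL in step 8 follows the sense of induction recalled for closely related substrates. If the Mosher esters of 13 show the opposite sense, the mirror-image ligand is used and nothing else changes. For Rh2(PTAD)4 in step 5, the crystal structure of 10 settles the choice of enantiomer.

**Ring B and diyne 22**

Step 1
Reactants: 1 1-bromo-3,5-dimethoxybenzene; 2 3,5-dimethoxybenzoyl chloride
Product: 3 (2-bromo-4,6-dimethoxyphenyl)(3,5-dimethoxyphenyl)methanone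
Conditions: AlCl3 (1.2 equiv), CH2Cl2, 0 °C
Reagents that add atoms: none
Why: Friedel–Crafts acylation should occur para to one methoxy group and ortho to bromine, the site this arene also offers to Vilsmeier formylation, and the minor isomer acylated between the two methoxy groups is removed at this stage.

Step 2
Reactants: 3 (2-bromo-4,6-dimethoxyphenyl)(3,5-dimethoxyphenyl)methanone
Product: 4 (2-bromo-6-hydroxy-4-methoxyphenyl)(3,5-dimethoxyphenyl)methanone
Conditions: BCl3 (1.5 equiv), CH2Cl2, −78 to 0 °C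
Reagents that add atoms: none
Why: Chelation-controlled ether cleavage: BCl3 bound to the ketone oxygen should remove only the methyl group of the ortho methoxy group through a six-membered chelate and leave the other four methyl ethers.

Step 3
Reactants: 4 (2-bromo-6-hydroxy-4-methoxyphenyl)(3,5-dimethoxyphenyl)methanone; 5 4-methoxybenzyl chloride
Product: 6 {2-bromo-4-methoxy-6-[(4-methoxybenzyl)oxy]phenyl}(3,5-dimethoxyphenyl)methanone
Conditions: K2CO3, n-Bu4NI (cat.), DMF, 60 °C
Reagents that add atoms: none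
Why: Williamson etherification of the hydrogen-bonded phenol installs the benzylic CH2 that becomes C2 of ring B together with its 4-methoxyphenyl group.

Step 4
Reactants: 6 {2-bromo-4-methoxy-6-[(4-methoxybenzyl)oxy]phenyl}(3,5-dimethoxyphenyl)methanone
Product: 7 hydrazone of ketone 6
Conditions: N2H4·H2O (20 equiv), AcOH (cat.), n-BuOH, 110 °C
Reagents that add atoms: hydrazine (as the monohydrate), NN
Why: Hydrazone condensation at the doubly ortho-substituted ketone needs forcing conditions, the large excess of hydrazine should suppress azine formation and the electron-rich aryl bromide should not undergo uncatalysed substitution.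

Step 5
Reactants: 7 hydrazone of ketone 6
Product: 9 (2R,3S)-4-bromo-3-(3,5-dimethoxyphenyl)-6-methoxy-2-(4-methoxyphenyl)-2,3-dihydro-1-benzofuran (cis isomer), via diaryldiazomethane 8 (not isolated)
Conditions: MnO2 (8 equiv), CH2Cl2, 0 °C; filtration; Rh2(PTAD)4 [dirhodium tetrakis((1-adamantyl)(phthalimido)acetate), 1 mol %, its enantiomer chosen for (2R,3S)-9], CH2Cl2, 0 °C to rt
Reagents that add atoms: none
Why: Oxidation to the diaryldiazomethane and loss of N2 on the chiral dirhodium tetracarboxylate give a donor/donor carbene that inserts into the p-methoxybenzylic C–H bond (1,5 C–H insertion), which closes ring B cis and sets C3 as S and C2 as R under control of the catalyst.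

Step 6
Reactants: 9 cis-(2R,3S)-bromide
Product: 10 (2S,3S)-4-bromo-3-(3,5-dimethoxyphenyl)-6-methoxy-2-(4-methoxyphenyl)-2,3-dihydro-1-benzofuran (trans isomer)
Conditions: CF3CO2H (2 equiv), CH2Cl2, 0 °C to rt
Reagents that add atoms: none
Why: Acid should ionise the p-methoxybenzylic C2–O bond reversibly and reclose the ring to the more stable trans isomer (thermodynamic epimerisation, C2 now S), while C3 is not involved.

Step 7
Reactants: 10 trans-(2S,3S)-bromide
Product: 11 ArB-carbaldehyde, (2S,3S)-3-(3,5-dimethoxyphenyl)-6-methoxy-2-(4-methoxyphenyl)-2,3-dihydro-1-benzofuran-4-carbaldehyde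
Conditions: n-BuLi (1.1 equiv), THF, −78 °C; DMF, −78 to 0 °C
Reagents that add atoms: N,N-dimethylformamide, CN(C)C=O
Why: Bromine–lithium exchange should outrun deprotonation of the benzylic C–H bonds at −78 °C and the aryllithium is formylated by DMF, with no stereocentre touched.

Step 8
Reactants: 11 ArB-carbaldehyde; 12 trimethylsilylacetylene (3 equiv)
Product: 13 (1S)-1-ArB-3-(trimethylsilyl)prop-2-yn-1-ol
Conditions: Et2Zn (3 equiv), (R)-BINOL (40 mol %), Cy2NH (5 mol %), Ti(OiPr)4 (1 equiv), Et2O, rt
Reagents that add atoms: none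
Why: BINOL–titanium catalysed addition of the alkynylzinc made in the flask; the (R)-ligand should deliver the alkyne to the Re face of the aldehyde and set the carbinol centre as S, the minor epimer being removed by chromatography.

Step 9
Reactants: 13 (1S)-1-ArB-3-(trimethylsilyl)prop-2-yn-1-ol
Product: 14 (1S)-1-ArB-3-(trimethylsilyl)prop-2-yn-1-yl methanesulfonate
Conditions: MsCl, Et3N, CH2Cl2, −78 °C; used crude at once
Reagents that add atoms: methanesulfonyl chloride, CS(=O)(=O)Cl
Why: Sulfonylation at low temperature leaves the carbinol configuration unchanged, and the two meta oxygen substituents of the aryl group should keep the benzylic mesylate from ionising before it is used.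

Step 10
Reactants: 14 propargylic mesylate; 15 4-methoxybenzaldehyde (1.5 equiv)
Product: 17 (1R,2R)-2-ArB-1-(4-methoxyphenyl)-4-(trimethylsilyl)but-3-yn-1-ol, via allenyl(ethyl)zinc 16 (not isolated)
Conditions: Pd(OAc)2 (5 mol %), PPh3 (5 mol %), Et2Zn (3 equiv), THF, −78 to −20 °C
Reagents that add atoms: none
Why: Marshall–Tamaru propargyl umpolung: zerovalent palladium displaces the mesylate anti (SN2'), transmetallation to zinc with retention gives allenylzinc 16, and SE2' addition to the aldehyde through a closed six-membered transition state should give the anti alcohol with net inversion at the propargylic carbon, which sets C3 and C2 of ring A (both R in the target).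

Step 11
Reactants: 17 anti homopropargylic alcohol; 18 trichloroethylene (1.1 equiv)
Product: 19 O-[(E)-1,2-dichlorovinyl] ether of alcohol 17
Conditions: KH (1.2 equiv), THF, 0 °C; then 18, −50 °C to rt
Reagents that add atoms: none
Why: Greene ynol ether synthesis, first half: the potassium alkoxide should add to dichloroacetylene formed in the flask from trichloroethylene and protonation gives the E-1,2-dichlorovinyl ether without touching either stereocentre.

Step 12
Reactants: 19 O-[(E)-1,2-dichlorovinyl] ether of alcohol 17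
Product: 21 O-[(triethylsilyl)ethynyl] ether of alcohol 17, via lithium alkynyl ether 20 (not isolated)
Conditions: n-BuLi (2.2 equiv), THF, −78 °C; Et3SiCl, −78 to 0 °C
Reagents that add atoms: chlorotriethylsilane, CC[Si](Cl)(CC)CC
Why: n-BuLi should eliminate HCl and then exchange the remaining chlorine for lithium to give lithium alkynyl ether 20, which is silylated on carbon; triethylsilyl is chosen as the smallest silyl group that survives step 13 and later leaves C7 under mild acid.

Step 13
Reactants: 21 O-[(triethylsilyl)ethynyl] ether of alcohol 17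
Product: 22 (1R,2S)-2-ArB-1-(4-methoxyphenyl)but-3-yn-1-yl (triethylsilyl)ethynyl ether (diyne)
Conditions: K2CO3 (0.3 equiv), MeOH/THF, 0 °C; used within hours
Reagents that add atoms: none
Why: Base-catalysed methanolysis should cleave the unhindered C–SiMe3 bond of the alkyne far faster than the C–SiEt3 bond of the ynol ether, so the terminal alkyne is freed selectively at 0 °C.

**Ring C and enyne 33**

Step 14
Reactants: 23 methyl 3-hydroxy-5-methoxybenzoate; 24 2-bromo-1-(3,5-dimethoxyphenyl)ethan-1-one
Product: 25 methyl 3-[2-(3,5-dimethoxyphenyl)-2-oxoethoxy]-5-methoxybenzoate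
Conditions: K2CO3, acetone, reflux
Reagents that add atoms: none
Why: Williamson etherification of the phenol with the α-bromoketone.

Step 15
Reactants: 25 methyl 3-[2-(3,5-dimethoxyphenyl)-2-oxoethoxy]-5-methoxybenzoate
Product: 26 methyl 3-(3,5-dimethoxyphenyl)-6-methoxy-1-benzofuran-4-carboxylate
Conditions: Bi(OTf)3 (10 mol %), CH2Cl2, reflux
Reagents that add atoms: none
Why: Lewis acid catalysed cyclodehydration (intramolecular Friedel–Crafts hydroxyalkylation, then loss of water) should close the furan ring of benzofuran C at the arene position para to the methoxy group, which places the ester at C4.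

Step 16
Reactants: 26 methyl 3-(3,5-dimethoxyphenyl)-6-methoxy-1-benzofuran-4-carboxylate; 27 4-bromoanisole
Product: 28 methyl ArC-carboxylate, methyl 3-(3,5-dimethoxyphenyl)-6-methoxy-2-(4-methoxyphenyl)-1-benzofuran-4-carboxylate
Conditions: Pd(OAc)2 (5 mol %), PCy3·HBF4 (10 mol %), PivOH (30 mol %), K2CO3, DMA, 110 °C
Reagents that add atoms: none
Why: Direct C2–H arylation of the benzofuran by concerted metalation–deprotonation at palladium with pivalate as proton shuttle.

Step 17
Reactants: 28 methyl ArC-carboxylate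
Product: 29 ArC-methanol
Conditions: LiAlH4, THF, 0 °C
Reagents that add atoms: none
Why: Hydride reduction of the ester to the benzylic alcohol.

Step 18
Reactants: 29 ArC-methanol
Product: 30 ArC-carbaldehyde
Conditions: MnO2, CH2Cl2, rt
Reagents that add atoms: none
Why: Oxidation of the benzylic alcohol by MnO2 should stop at the aldehyde.

Step 19
Reactants: 30 ArC-carbaldehyde
Product: 31 (E)-1-ArC-2-iodoethene
Conditions: CrCl2 (6 equiv), CHI3 (2 equiv), THF, 0 °C to rt
Reagents that add atoms: iodoform, IC(I)I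
Why: Takai olefination: the gem-dichromium species from iodoform and CrCl2 should add to the aldehyde and eliminate to give the E-vinyl iodide.

Step 20
Reactants: 31 (E)-1-ArC-2-iodoethene; 12 trimethylsilylacetylene
Product: 32 [(E)-4-ArC-but-3-en-1-yn-1-yl]trimethylsilane
Conditions: Pd(PPh3)2Cl2 (3 mol %), CuI (6 mol %), Et3N, THF, rt
Reagents that add atoms: none
Why: Sonogashira coupling with retention of the E geometry.

Step 21
Reactants: 32 [(E)-4-ArC-but-3-en-1-yn-1-yl]trimethylsilane
Product: 33 (E)-1-ArC-but-1-en-3-yne (enyne)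
Conditions: K2CO3, MeOH/THF, rt
Reagents that add atoms: none
Why: Methanolysis of the C–SiMe3 bond frees the terminal alkyne.

**Union and end game**

Step 22
Reactants: 22 diyne; 33 enyne (1.5 equiv)
Product: 34 7-triethylsilyl nonamethyl ether of the target: (2R,3R) in ring A; (2S,3S) in ring B; E alkene
Conditions: Cp*RuCl(cod) (10 mol %), ClCH2CH2Cl, 20 °C, slow addition of 22 to 33 and catalyst, argon
Reagents that add atoms: none
Why: Proposed new method: Cp*RuCl (divalent ruthenium, freed from cod) binds both alkynes of 22 and couples them oxidatively to a ruthenacyclopentadiene with H and SiEt3 on the carbons next to ruthenium, which already forms C3a–C7a; the terminal alkyne of 33 then adds across the Ru–C4 bond and reductive elimination forms C4–C5 and C6–C7 and releases the arene. The closest known reaction type is the Cp*RuCl(cod)-catalysed cyclotrimerisation of ynamide- or ether-tethered 1,6-diynes with terminal alkynes to indolines and dihydroisobenzofurans; an ynol ether, with oxygen directly on the alkyne, has not been used as the tether. The dihydrofuran ring of A closes in the metallacycle-forming step (five-membered ring by alkyne–alkyne coupling across the C3–C2–O1 tether) and the benzene ring of A closes by formal (2+2+2) insertion and reductive elimination. No stereocentre is formed: C2 and C3 of ring A sit on the tether as the anti pair from step 10 and are not touched, and the E alkene arrives intact in 33. The step needs the vinyl group at C5 and not C6, which the SiEt3 group should secure because the substituted alkyne carbon bonds to the unhindered C4 terminus and so ends meta to silicon, and it needs cross-coupling over diyne self-coupling, secured by slow addition of 22 to excess 33. Turnover near 20 °C is required to outrun retro-ene and sigmatropic loss of the secondary benzylic ynol ether, which the silyl cap also slows.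

Step 23
Reactants: 34 7-triethylsilyl nonamethyl ether
Product: 35 nonamethyl ether of the target
Conditions: CF3CO2H (10 equiv), CH2Cl2, 0 °C, 30 min; aqueous NaHCO3
Reagents that add atoms: none
Why: Ipso protodesilylation: protonation at C7, ortho to O1 and stabilised by the β-silicon effect, should be faster than protonation of the stilbene or ionisation of the benzylic ethers in dilute acid at 0 °C, and no stereocentre is involved.

Step 24
Reactants: 35 nonamethyl ether of the target
Product: 36 CNP0135983.1 (target)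
Conditions: BCl3 (20 equiv), n-Bu4NI (20 equiv), CH2Cl2, −78 to 0 °C; MeOH, then aqueous NaHCO3
Reagents that add atoms: none
Why: BCl3 activates each aryl methyl ether and iodide removes the methyl group as iodomethane; this milder pair is chosen over BBr3 to limit acid-promoted Friedel–Crafts closure of the stilbene onto the neighbouring 3,5-dioxygenated ring and opening of the benzylic C2–O bonds, so the four stereocentres should be kept.

**Compound list**

1 | 1-bromo-3,5-dimethoxybenzene | COc1cc(Br)cc(OC)c1 | starting material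
2 | 3,5-dimethoxybenzoyl chloride | COc1cc(cc(OC)c1)C(Cl)=O | starting material
3 | (2-bromo-4,6-dimethoxyphenyl)(3,5-dimethoxyphenyl)methanone | COc1cc(OC)cc(c1)C(=O)c1c(Br)cc(OC)cc1OC | intermediate
4 | (2-bromo-6-hydroxy-4-methoxyphenyl)(3,5-dimethoxyphenyl)methanone | COc1cc(OC)cc(c1)C(=O)c1c(Br)cc(OC)cc1O | intermediate
5 | 4-methoxybenzyl chloride | COc1ccc(CCl)cc1 | starting material
6 | {2-bromo-4-methoxy-6-[(4-methoxybenzyl)oxy]phenyl}(3,5-dimethoxyphenyl)methanone | COc1ccc(COc2cc(OC)cc(Br)c2C(=O)c2cc(OC)cc(OC)c2)cc1 | intermediate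
7 | hydrazone of ketone 6 | COc1ccc(COc2cc(OC)cc(Br)c2C(=NN)c2cc(OC)cc(OC)c2)cc1 | intermediate
8 | diaryldiazomethane from 7 | COc1ccc(COc2cc(OC)cc(Br)c2C(=[N+]=[N-])c2cc(OC)cc(OC)c2)cc1 | intermediate
9 | (2R,3S)-4-bromo-3-(3,5-dimethoxyphenyl)-6-methoxy-2-(4-methoxyphenyl)-2,3-dihydro-1-benzofuran (cis) | Brc1cc(OC)cc2c1[C@H](c1cc(OC)cc(OC)c1)[C@H](c1ccc(OC)cc1)O2 | intermediate
10 | (2S,3S)-4-bromo-3-(3,5-dimethoxyphenyl)-6-methoxy-2-(4-methoxyphenyl)-2,3-dihydro-1-benzofuran (trans) | Brc1cc(OC)cc2c1[C@H](c1cc(OC)cc(OC)c1)[C@@H](c1ccc(OC)cc1)O2 | intermediate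
11 | ArB-carbaldehyde | O=Cc1cc(OC)cc2c1[C@H](c1cc(OC)cc(OC)c1)[C@@H](c1ccc(OC)cc1)O2 | intermediate
12 | trimethylsilylacetylene | C#C[Si](C)(C)C | starting material
13 | (1S)-1-ArB-3-(trimethylsilyl)prop-2-yn-1-ol | C[Si](C)(C)C#C[C@@H](O)c1cc(OC)cc2c1[C@H](c1cc(OC)cc(OC)c1)[C@@H](c1ccc(OC)cc1)O2 | intermediate
14 | (1S)-1-ArB-3-(trimethylsilyl)prop-2-yn-1-yl methanesulfonate | C[Si](C)(C)C#C[C@@H](OS(C)(=O)=O)c1cc(OC)cc2c1[C@H](c1cc(OC)cc(OC)c1)[C@@H](c1ccc(OC)cc1)O2 | intermediate
15 | 4-methoxybenzaldehyde | COc1ccc(C=O)cc1 | starting material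
16 | ethyl[(aR)-3-ArB-1-(trimethylsilyl)propa-1,2-dien-1-yl]zinc | CC[Zn]C([Si](C)(C)C)=[C@]=C([H])c1cc(OC)cc2c1[C@H](c1cc(OC)cc(OC)c1)[C@@H](c1ccc(OC)cc1)O2 | intermediate
17 | (1R,2R)-2-ArB-1-(4-methoxyphenyl)-4-(trimethylsilyl)but-3-yn-1-ol | C[Si](C)(C)C#C[C@@H](c1cc(OC)cc2c1[C@H](c1cc(OC)cc(OC)c1)[C@@H](c1ccc(OC)cc1)O2)[C@H](c1ccc(OC)cc1)O | intermediate
18 | trichloroethylene | ClC=C(Cl)Cl | starting material
19 | O-[(E)-1,2-dichlorovinyl] ether of 17 | C[Si](C)(C)C#C[C@@H](c1cc(OC)cc2c1[C@H](c1cc(OC)cc(OC)c1)[C@@H](c1ccc(OC)cc1)O2)[C@H](c1ccc(OC)cc1)O/C(Cl)=C\Cl | intermediate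
20 | lithium alkynyl ether (lithium acetylide of the ethynyl ether of 17) | C[Si](C)(C)C#C[C@@H](c1cc(OC)cc2c1[C@H](c1cc(OC)cc(OC)c1)[C@@H](c1ccc(OC)cc1)O2)[C@H](c1ccc(OC)cc1)OC#C[Li] | intermediate
21 | O-[(triethylsilyl)ethynyl] ether of 17 | C[Si](C)(C)C#C[C@@H](c1cc(OC)cc2c1[C@H](c1cc(OC)cc(OC)c1)[C@@H](c1ccc(OC)cc1)O2)[C@H](c1ccc(OC)cc1)OC#C[Si](CC)(CC)CC | intermediate
22 | (1R,2S)-2-ArB-1-(4-methoxyphenyl)but-3-yn-1-yl (triethylsilyl)ethynyl ether | C#C[C@@H](c1cc(OC)cc2c1[C@H](c1cc(OC)cc(OC)c1)[C@@H](c1ccc(OC)cc1)O2)[C@H](c1ccc(OC)cc1)OC#C[Si](CC)(CC)CC | intermediate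
23 | methyl 3-hydroxy-5-methoxybenzoate | COC(=O)c1cc(O)cc(OC)c1 | starting material
24 | 2-bromo-1-(3,5-dimethoxyphenyl)ethan-1-one | COc1cc(cc(OC)c1)C(=O)CBr | starting material
25 | methyl 3-[2-(3,5-dimethoxyphenyl)-2-oxoethoxy]-5-methoxybenzoate | COC(=O)c1cc(OC)cc(OCC(=O)c2cc(OC)cc(OC)c2)c1 | intermediate
26 | methyl 3-(3,5-dimethoxyphenyl)-6-methoxy-1-benzofuran-4-carboxylate | COC(=O)c1cc(OC)cc2occ(-c3cc(OC)cc(OC)c3)c12 | intermediate
27 | 4-bromoanisole | COc1ccc(Br)cc1 | starting material
28 | methyl ArC-carboxylate | COC(=O)c1cc(OC)cc2oc(-c3ccc(OC)cc3)c(-c3cc(OC)cc(OC)c3)c12 | intermediate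
29 | ArC-methanol | OCc1cc(OC)cc2oc(-c3ccc(OC)cc3)c(-c3cc(OC)cc(OC)c3)c12 | intermediate
30 | ArC-carbaldehyde | O=Cc1cc(OC)cc2oc(-c3ccc(OC)cc3)c(-c3cc(OC)cc(OC)c3)c12 | intermediate
31 | (E)-1-ArC-2-iodoethene | I/C=C/c1cc(OC)cc2oc(-c3ccc(OC)cc3)c(-c3cc(OC)cc(OC)c3)c12 | intermediate
32 | [(E)-4-ArC-but-3-en-1-yn-1-yl]trimethylsilane | C[Si](C)(C)C#C/C=C/c1cc(OC)cc2oc(-c3ccc(OC)cc3)c(-c3cc(OC)cc(OC)c3)c12 | intermediate
33 | (E)-1-ArC-but-1-en-3-yne | C#C/C=C/c1cc(OC)cc2oc(-c3ccc(OC)cc3)c(-c3cc(OC)cc(OC)c3)c12 | intermediate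
34 | 7-triethylsilyl nonamethyl ether of the target | COc1ccc(-c2oc3cc(OC)cc(/C=C/c4cc([Si](CC)(CC)CC)c5c(c4)[C@@H](c4cc(OC)cc6c4[C@H](c4cc(OC)cc(OC)c4)[C@@H](c4ccc(OC)cc4)O6)[C@H](c4ccc(OC)cc4)O5)c3c2-c2cc(OC)cc(OC)c2)cc1 | intermediate
35 | nonamethyl ether of the target | COc1ccc(-c2oc3cc(OC)cc(/C=C/c4ccc5c(c4)[C@@H](c4cc(OC)cc6c4[C@H](c4cc(OC)cc(OC)c4)[C@@H](c4ccc(OC)cc4)O6)[C@H](c4ccc(OC)cc4)O5)c3c2-c2cc(OC)cc(OC)c2)cc1 | intermediate
36 | CNP0135983.1 | Oc1ccc(-c2oc3cc(O)cc(/C=C/c4ccc5c(c4)[C@@H](c4cc(O)cc6c4[C@H](c4cc(O)cc(O)c4)[C@@H](c4ccc(O)cc4)O6)[C@H](c4ccc(O)cc4)O5)c3c2-c2cc(O)cc(O)c2)cc1 | target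

**Step count and risks**

Total step count: 24. Longest linear sequence: 16 steps (steps 1–13, then 22–24).

Steps most likely to fail:

1. Step 22 (the proposed new method). The ynol ether may fragment before the metallacycle forms, by retro-ene loss of a silylketene or by sigmatropic shift into the anisyl ring. Oxidative cyclisation may also be slow with a silyl group next to ruthenium, the diyne may couple with itself, or regiocontrol may be lost. Fallback (known chemistry): ring A is closed by the same donor/donor carbene C–H insertion that makes ring B, and the halves are joined by a Heck reaction. It sets out from bromide 10 and aldehyde 30 and comes back at nonamethyl ether 35. Commercial 5-bromosalicylaldehyde is etherified with 5 (K2CO3, DMF) to 5-bromo-2-[(4-methoxybenzyl)oxy]benzaldehyde F1. Bromide 10 is lithiated (n-BuLi, THF, −78 °C) and added to F1 to give the diaryl carbinol F2, which Dess–Martin periodinane oxidises to the diaryl ketone F3. Hydrazine gives the hydrazone F4, MnO2 the diazo compound F5, and Rh2(PTAD)4, its enantiomer chosen here for the (2S,3R) product, should close ring A to the cis-dihydrobenzofuran F6. CF3CO2H epimerises C2 to the trans-(2R,3R) bromide F7. Aldehyde 30 is methylenated (Ph3P=CH2, THF) to the 4-vinylbenzofuran F8, and Heck coupling of F7 with F8 (Pd(OAc)2, P(o-tol)3, Et3N, DMF, 100 °C) gives 35.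

2. Step 10. The benzylic propargylic mesylate may ionise before oxidative addition, the aryl-substituted allenyl metal may racemise through propargyl isomers, and the hindered allenylzinc may add slowly to the electron-rich aldehyde. Fallback: an isolable allenylboron reagent replaces the transient allenylzinc. It sets out from 13 and comes back at 17. Methyl chloroformate and pyridine give the propargylic methyl carbonate F9. Copper-catalysed anti SN2' borylation (CuOtBu, Xantphos, B2pin2, THF, rt) gives the (aS)-allenyl pinacolboronate F10. Heating F10 with 15 in toluene (closed six-membered transition state, same net inversion and anti selectivity) and aqueous work-up give 17.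

3. Step 11. The potassium alkoxide may fragment by retro-propargylation with loss of 4-methoxybenzaldehyde, the trimethylsilyl group may move from carbon to alkoxide oxygen, and base may isomerise the alkyne to an allene. Fallback: the ynol ether is built from a formate without forming an alkoxide. It sets out from 17 and comes back at 21. Acetic formic anhydride and pyridine give the formate F11, and PPh3/CCl4 (THF, 60 °C) converts the formyl C=O into the 2,2-dichlorovinyl ether F12. n-BuLi (2.2 equiv, −78 °C) eliminates and rearranges to lithium alkynyl ether 20, which Et3SiCl converts into 21.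

Further compounds
F1 | step 22 | 5-bromo-2-[(4-methoxybenzyl)oxy]benzaldehyde | COc1ccc(COc2ccc(Br)cc2C=O)cc1
F2 | step 22 | ArB{5-bromo-2-[(4-methoxybenzyl)oxy]phenyl}methanol (carbinol epimers) | COc1ccc(COc2ccc(Br)cc2C(O)c2cc(OC)cc3c2[C@H](c2cc(OC)cc(OC)c2)[C@@H](c2ccc(OC)cc2)O3)cc1
F3 | step 22 | ArB{5-bromo-2-[(4-methoxybenzyl)oxy]phenyl}methanone | COc1ccc(COc2ccc(Br)cc2C(=O)c2cc(OC)cc3c2[C@H](c2cc(OC)cc(OC)c2)[C@@H](c2ccc(OC)cc2)O3)cc1
F4 | step 22 | hydrazone of ketone F3 | COc1ccc(COc2ccc(Br)cc2C(=NN)c2cc(OC)cc3c2[C@H](c2cc(OC)cc(OC)c2)[C@@H](c2ccc(OC)cc2)O3)cc1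
F5 | step 22 | diaryldiazomethane from F4 | COc1ccc(COc2ccc(Br)cc2C(=[N+]=[N-])c2cc(OC)cc3c2[C@H](c2cc(OC)cc(OC)c2)[C@@H](c2ccc(OC)cc2)O3)cc1
F6 | step 22 | (2S,3R)-3-ArB-5-bromo-2-(4-methoxyphenyl)-2,3-dihydro-1-benzofuran (cis) | Brc1ccc2c(c1)[C@@H](c1cc(OC)cc3c1[C@H](c1cc(OC)cc(OC)c1)[C@@H](c1ccc(OC)cc1)O3)[C@@H](c1ccc(OC)cc1)O2
F7 | step 22 | (2R,3R)-3-ArB-5-bromo-2-(4-methoxyphenyl)-2,3-dihydro-1-benzofuran (trans) | Brc1ccc2c(c1)[C@@H](c1cc(OC)cc3c1[C@H](c1cc(OC)cc(OC)c1)[C@@H](c1ccc(OC)cc1)O3)[C@H](c1ccc(OC)cc1)O2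
F8 | step 22 | 4-ethenyl-3-(3,5-dimethoxyphenyl)-6-methoxy-2-(4-methoxyphenyl)-1-benzofuran | C=Cc1cc(OC)cc2oc(-c3ccc(OC)cc3)c(-c3cc(OC)cc(OC)c3)c12
F9 | step 10 | (1S)-1-ArB-3-(trimethylsilyl)prop-2-yn-1-yl methyl carbonate | C[Si](C)(C)C#C[C@@H](OC(=O)OC)c1cc(OC)cc2c1[C@H](c1cc(OC)cc(OC)c1)[C@@H](c1ccc(OC)cc1)O2
F10 | step 10 | 2-[(aS)-3-ArB-1-(trimethylsilyl)propa-1,2-dien-1-yl]-4,4,5,5-tetramethyl-1,3,2-dioxaborolane | CC1(C)OB(OC1(C)C)C([Si](C)(C)C)=[C@]=C([H])c1cc(OC)cc2c1[C@H](c1cc(OC)cc(OC)c1)[C@@H](c1ccc(OC)cc1)O2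
F11 | step 11 | formate of alcohol 17 | C[Si](C)(C)C#C[C@@H](c1cc(OC)cc2c1[C@H](c1cc(OC)cc(OC)c1)[C@@H](c1ccc(OC)cc1)O2)[C@H](c1ccc(OC)cc1)OC=O
F12 | step 11 | O-(2,2-dichlorovinyl) ether of alcohol 17 | C[Si](C)(C)C#C[C@@H](c1cc(OC)cc2c1[C@H](c1cc(OC)cc(OC)c1)[C@@H](c1ccc(OC)cc1)O2)[C@H](c1ccc(OC)cc1)OC=C(Cl)Cl
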